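## Retrosynthetic overview

1. The C3–O bond is made last. A (2S)-2-aryl-4-siloxy-2H-chromene is oxidised on the face anti to the aryl group (Rubottom), and all silyl groups are then removed.
2. The C2–C1′ bond is the fragment union. It is a Rh-catalysed enantioselective silylative conjugate arylation of 5-hydroxy-7-methoxy-6-prenylchromone with an arylzinc reagent made from catechol.
3. The chromone (C4–C4a and O1–C2 bonds) comes from an ortho-lithiated 2-bromo-3,5-dimethoxy-4-prenylphenoxide and a 3-ethoxyacryloyl Weinreb amide (from ethyl vinyl ether and oxalyl chloride). A chelation-controlled 5-O-demethylation follows.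
4. The phenol comes from resorcinol by O-methylation, directed ortho-metalation/prenylation and Ir-catalysed C–H borylation/oxidation.
5. Rings A and B are bought as benzene rings. The only ring formed is the pyranone ring C (step 7), and its C2=C3 bond is functionalised stereoselectively in steps 12 and 13.

Assumption: positions carry flavonoid numbering, and the sense of induction of (S)-BINAP is taken from the established model for cyclic enones and 4-quinolones. If a first run shows the opposite sense, (R)-BINAP is used.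

## Route

**Step 1**
Reactants: 1 resorcinol
Product: 2 1,3-dimethoxybenzene
Conditions: MeI (2.5 equiv), K2CO3, acetone, reflux
Reagents that add atoms: iodomethane, CI
Why: Williamson ether synthesis caps both phenols and gives a symmetric arene with two groups that direct lithiation.

**Step 2**
Reactants: 2 1,3-dimethoxybenzene; 3 prenyl bromide (1-bromo-3-methylbut-2-ene)
Product: 5 1,3-dimethoxy-2-(3-methylbut-2-en-1-yl)benzene, via 2,6-dimethoxyphenyllithium 4 (not isolated)
Conditions: n-BuLi, THF, 0 °C to rt; then 3, −78 °C to rt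
Reagents that add atoms: n-butyllithium, [Li]CCCC (Li in 4 only)
Why: Directed ortho-metalation occurs only at the C–H flanked by both methoxy groups, and the aryllithium displaces the primary allylic bromide in SN2 fashion, so the prenyl group sits between the future 5-O and 7-O.

**Step 3**
Reactants: 5 1,3-dimethoxy-2-(3-methylbut-2-en-1-yl)benzene
Product: 7 3,5-dimethoxy-4-(3-methylbut-2-en-1-yl)phenol, via aryl pinacol boronate 6 (not isolated)
Conditions: [Ir(OMe)(cod)]2 (1.5 mol %), dtbpy (3 mol %), B2pin2, THF, 70 °C; then 30 % H2O2, aq NaOH, 0 °C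
Reagents that add atoms: bis(pinacolato)diboron, CC1(C)OB(OC1(C)C)B1OC(C)(C)C(C)(C)O1 (Bpin in 6 only); hydrogen peroxide, OO
Why: Sterically governed Ir-catalysed aromatic C–H borylation reaches only the one ring C–H with no ortho substituent (para to prenyl), and basic peroxide converts C–B to C–O without epoxidising the unactivated trisubstituted alkene.

**Step 4**
Reactants: 7 3,5-dimethoxy-4-(3-methylbut-2-en-1-yl)phenol
Product: 8 2-bromo-3,5-dimethoxy-4-(3-methylbut-2-en-1-yl)phenol
Conditions: NBS (1.0 equiv), CH2Cl2, −78 to −40 °C, dark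
Reagents that add atoms: N-bromosuccinimide, O=C1CCC(=O)N1Br
Why: In this electrophilic aromatic bromination the phloroglucinol-type ring reacts much faster than the alkene at low temperature, the para position is blocked and the two ortho positions are equivalent, so one regioisomer forms.

**Step 5**
Reactants: 9 ethyl vinyl ether; 10 oxalyl chloride
Product: 12 (E)-3-ethoxyacryloyl chloride, via (E)-4-ethoxy-2-oxobut-3-enoyl chloride 11 (not isolated)
Conditions: neat, 0 °C to rt, 12 h; then 120 °C, 30 min; distil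
Reagents that add atoms: none
Why: Electrophilic acylation of the enol ether with loss of HCl, followed by thermal decarbonylation of the α-keto acid chloride, is the standard preparation of this acid chloride.

**Step 6**
Reactants: 12 (E)-3-ethoxyacryloyl chloride
Product: 13 (E)-3-ethoxy-N-methoxy-N-methylprop-2-enamide
Conditions: MeNH(OMe)·HCl, pyridine, CH2Cl2, 0 °C to rt
Reagents that add atoms: N,O-dimethylhydroxylamine hydrochloride, CNOC.Cl
Why: Schotten–Baumann-type acylation at the acid chloride carbon is far faster than attack at the β-carbon, so the Weinreb amide keeps its E-enol ether.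

**Step 7**
Reactants: 8 2-bromo-3,5-dimethoxy-4-(3-methylbut-2-en-1-yl)phenol; 13 (E)-3-ethoxy-N-methoxy-N-methylprop-2-enamide
Product: 16 5,7-dimethoxy-6-(3-methylbut-2-en-1-yl)-4H-chromen-4-one, via ortho-lithiated lithium phenoxide 14 (not isolated), via o-hydroxyaryl ethoxyvinyl ketone 15 (not isolated)
Conditions: n-BuLi (2.2 equiv), THF, −78 °C; 13, −78 to 0 °C; then 2 M HCl, THF, rt
Reagents that add atoms: n-butyllithium, [Li]CCCC (Li in 14 only)
Why: Deprotonation and Br–Li exchange give the dianion, the Weinreb ketone synthesis stops at the chelated adduct, and the acid quench releases the o-hydroxyaryl β-ethoxyvinyl ketone, which closes ring C by oxa-Michael addition and elimination of ethanol.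

**Step 8**
Reactants: 16 5,7-dimethoxy-6-(3-methylbut-2-en-1-yl)-4H-chromen-4-one
Product: 17 5-hydroxy-7-methoxy-6-(3-methylbut-2-en-1-yl)-4H-chromen-4-one
Conditions: anhydrous MgI2 (2.5 equiv), THF, 60 °C; cold 0.5 M HCl work-up
Reagents that add atoms: none
Why: In this chelation-controlled ether cleavage Mg(II) binds between C4=O and the twisted 5-OMe, so iodide removes only that methyl group (SN2), and this mild Lewis acid leaves prenyl side chains of flavonoids intact.

**Step 9**
Reactants: 18 catechol
Product: 19 2-methoxyphenol (guaiacol)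
Conditions: MeI (1.0 equiv), K2CO3 (1.0 equiv), acetone, reflux; veratrole removed by base extraction
Reagents that add atoms: iodomethane, CI
Why: Mono-Williamson etherification with one equivalent of base and electrophile gives mainly the monoether, and it is separated easily because it is the only extractable monophenol.

**Step 10**
Reactants: 19 2-methoxyphenol
Product: 20 4-bromo-2-methoxyphenol
Conditions: NBS, MeCN, 0 °C
Reagents that add atoms: N-bromosuccinimide, O=C1CCC(=O)N1Br
Why: Electrophilic aromatic bromination is directed para to the stronger donor, the free OH, which is the carbon that becomes C1′.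

**Step 11**
Reactants: 20 4-bromo-2-methoxyphenol
Product: 21 (4-bromo-2-methoxyphenoxy)(tert-butyl)dimethylsilane
Conditions: TBSCl, imidazole, CH2Cl2, rt
Reagents that add atoms: tert-butyldimethylsilyl chloride, CC(C)(C)[Si](C)(C)Cl
Why: Standard silyl protection removes the acidic proton, and the TBS ether survives n-BuLi at −78 °C, zinc salts and neutral oxidants.

**Step 12**
Reactants: 17 5-hydroxy-7-methoxy-6-(3-methylbut-2-en-1-yl)-4H-chromen-4-one; 21 (4-bromo-2-methoxyphenoxy)(tert-butyl)dimethylsilane
Product: 25 (2S)-2-[4-(tert-butyldimethylsilyloxy)-3-methoxyphenyl]-7-methoxy-6-(3-methylbut-2-en-1-yl)-4,5-bis(trimethylsilyloxy)-2H-chromene, via 5-O-TMS chromone 22 (not isolated), via aryllithium 23 (not isolated), via arylzinc chloride 24 (not isolated)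
Conditions: flask A: 21 (2 equiv), n-BuLi, THF, −78 °C, then ZnCl2, to rt; flask B: 17, NaH, THF, 0 °C, then Me3SiCl (3.5 equiv), rt; combine with [RhCl(C2H4)2]2 (2.5 mol %) and (S)-BINAP (5.5 mol %), THF, 20 °C, dark; cold pentane/aq NaHCO3 work-up, used at once
Reagents that add atoms: chlorotrimethylsilane, C[Si](C)(C)Cl; n-butyllithium, [Li]CCCC (Li in 23 only); zinc chloride, Cl[Zn]Cl (ZnCl in 24 only)
Why: Proposed new method: enantioselective silylative conjugate arylation of a chromone, in which 24 transmetalates to the (S)-BINAP–Rh(I) chloride, the aryl–Rh species inserts the C2=C3 bond of 22 on the face left open by the ligand (same quadrant picture as for cyclic enones, giving 2S here), and Me3SiCl silylates the oxa-π-allyl rhodium enolate before it can be protonated or expel the C8a aryloxide (β-oxygen elimination, the ring-opening and racemisation channel of flavanone enolates), which regenerates Rh–Cl and stores C2 in a silyl enol ether ready for oxygenation; the closest known reactions are the Rh/BINAP-catalysed 1,4-addition of arylzinc chlorides with Me3SiCl to 4-quinolones and 2,3-dihydro-4-pyridones and the aqueous Rh-catalysed 1,4-addition of arylboronic acids to chromones, whereas the organozinc/chlorosilane version on a chromone with isolation of the 4-siloxy-2H-chromene has not been shown.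

**Step 13**
Reactants: 25 (2S)-2-[4-(tert-butyldimethylsilyloxy)-3-methoxyphenyl]-7-methoxy-6-(3-methylbut-2-en-1-yl)-4,5-bis(trimethylsilyloxy)-2H-chromene
Product: 28 (2R,3R)-3,5-dihydroxy-2-(4-hydroxy-3-methoxyphenyl)-7-methoxy-6-(3-methylbut-2-en-1-yl)chroman-4-one (CNP0164735.1), via siloxy epoxide 26 (not isolated), via 3-O-TMS ketone 27 (not isolated)
Conditions: DMDO (1.05 equiv, dried acetone solution), CH2Cl2, −78 °C; then TBAF/AcOH (1:1, 3.5 equiv), THF, −78 to 0 °C
Reagents that add atoms: dimethyldioxirane, CC1(C)OO1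
Why: In this Rubottom oxidation the very electron-rich silyl enol ether is epoxidised at −78 °C much faster than the prenyl alkene and on the face anti to the pseudo-axial 2-aryl group, silyl migration gives the 2,3-trans 3-siloxy ketone (sets C3 = R, and the C2 descriptor becomes R by priority change only), and acetic-acid-buffered fluoride removes all three silyl groups without enolising C3 or opening ring C.

## Compound list

1 | resorcinol | Oc1cccc(O)c1 | starting material
2 | 1,3-dimethoxybenzene | COc1cccc(OC)c1 | intermediate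
3 | prenyl bromide (1-bromo-3-methylbut-2-ene) | CC(C)=CCBr | starting material
4 | 2,6-dimethoxyphenyllithium | COc1cccc(OC)c1[Li] | intermediate
5 | 1,3-dimethoxy-2-(3-methylbut-2-en-1-yl)benzene | COc1cccc(OC)c1CC=C(C)C | intermediate
6 | 2-[3,5-dimethoxy-4-(3-methylbut-2-en-1-yl)phenyl]-4,4,5,5-tetramethyl-1,3,2-dioxaborolane | COc1cc(B2OC(C)(C)C(C)(C)O2)cc(OC)c1CC=C(C)C | intermediate
7 | 3,5-dimethoxy-4-(3-methylbut-2-en-1-yl)phenol | COc1cc(O)cc(OC)c1CC=C(C)C | intermediate
8 | 2-bromo-3,5-dimethoxy-4-(3-methylbut-2-en-1-yl)phenol | COc1cc(O)c(Br)c(OC)c1CC=C(C)C | intermediate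
9 | ethyl vinyl ether | CCOC=C | starting material
10 | oxalyl chloride | O=C(Cl)C(=O)Cl | starting material
11 | (E)-4-ethoxy-2-oxobut-3-enoyl chloride | CCO/C=C/C(=O)C(=O)Cl | intermediate
12 | (E)-3-ethoxyacryloyl chloride | CCO/C=C/C(=O)Cl | intermediate
13 | (E)-3-ethoxy-N-methoxy-N-methylprop-2-enamide | CCO/C=C/C(=O)N(C)OC | intermediate
14 | lithium 2-lithio-3,5-dimethoxy-4-(3-methylbut-2-en-1-yl)phenoxide | COc1cc(O[Li])c([Li])c(OC)c1CC=C(C)C | intermediate
15 | (E)-3-ethoxy-1-[2-hydroxy-4,6-dimethoxy-5-(3-methylbut-2-en-1-yl)phenyl]prop-2-en-1-one | CCO/C=C/C(=O)c1c(O)cc(OC)c(CC=C(C)C)c1OC | intermediate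
16 | 5,7-dimethoxy-6-(3-methylbut-2-en-1-yl)-4H-chromen-4-one | COc1cc2occc(=O)c2c(OC)c1CC=C(C)C | intermediate
17 | 5-hydroxy-7-methoxy-6-(3-methylbut-2-en-1-yl)-4H-chromen-4-one | COc1cc2occc(=O)c2c(O)c1CC=C(C)C | intermediate
18 | catechol | Oc1ccccc1O | starting material
19 | 2-methoxyphenol | COc1ccccc1O | intermediate
20 | 4-bromo-2-methoxyphenol | COc1cc(Br)ccc1O | intermediate
21 | (4-bromo-2-methoxyphenoxy)(tert-butyl)dimethylsilane | COc1cc(Br)ccc1O[Si](C)(C)C(C)(C)C | intermediate
22 | 7-methoxy-6-(3-methylbut-2-en-1-yl)-5-(trimethylsilyloxy)-4H-chromen-4-one | COc1cc2occc(=O)c2c(O[Si](C)(C)C)c1CC=C(C)C | intermediate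
23 | [4-(tert-butyldimethylsilyloxy)-3-methoxyphenyl]lithium | COc1cc([Li])ccc1O[Si](C)(C)C(C)(C)C | intermediate
24 | [4-(tert-butyldimethylsilyloxy)-3-methoxyphenyl]zinc chloride | COc1cc([Zn]Cl)ccc1O[Si](C)(C)C(C)(C)C | intermediate
25 | (2S)-2-[4-(tert-butyldimethylsilyloxy)-3-methoxyphenyl]-7-methoxy-6-(3-methylbut-2-en-1-yl)-4,5-bis(trimethylsilyloxy)-2H-chromene | COc1cc([C@H]2Oc3cc(OC)c(CC=C(C)C)c(O[Si](C)(C)C)c3C(O[Si](C)(C)C)=C2)ccc1O[Si](C)(C)C(C)(C)C | intermediate
26 | 3,4-epoxide of 25 with the epoxide oxygen trans to the 2-aryl group, (2R,3R,4R) in flavan numbering | COc1cc([C@H]2Oc3cc(OC)c(CC=C(C)C)c(O[Si](C)(C)C)c3[C@@]4(O[Si](C)(C)C)[C@@H]2O4)ccc1O[Si](C)(C)C(C)(C)C | intermediate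
27 | (2R,3R)-2-[4-(tert-butyldimethylsilyloxy)-3-methoxyphenyl]-7-methoxy-6-(3-methylbut-2-en-1-yl)-3,5-bis(trimethylsilyloxy)chroman-4-one | COc1cc([C@H]2Oc3cc(OC)c(CC=C(C)C)c(O[Si](C)(C)C)c3C(=O)[C@@H]2O[Si](C)(C)C)ccc1O[Si](C)(C)C(C)(C)C | intermediate
28 | (2R,3R)-3,5-dihydroxy-2-(4-hydroxy-3-methoxyphenyl)-7-methoxy-6-(3-methylbut-2-en-1-yl)chroman-4-one | COc1cc([C@H]2Oc3cc(OC)c(CC=C(C)C)c(O)c3C(=O)[C@@H]2O)ccc1O | target

## Step count and risks

Total step count: 13.
Longest linear sequence: 8 (steps 1, 2, 3, 4, 7, 8, 12, 13). Steps 5–6 and steps 9–11 are side branches.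

**Step 12 (the new step).**
- Risks: the electron-rich chromone may react slowly, uncatalysed addition to a transient 4-siloxybenzopyrylium chloride may erode the ee, and β-oxygen elimination may open the ring.
- The fallback uses known chemistry. It sets out from 21 and 17 and comes back at 25.
- Bromide 21 is lithiated (n-BuLi, THF, −78 °C, giving 23), quenched with B(OiPr)3 and hydrolysed with aq NH4Cl. This gives [4-(tert-butyldimethylsilyloxy)-3-methoxyphenyl]boronic acid F1.
- The established aqueous Rh(I)-catalysed asymmetric 1,4-addition of arylboronic acids to chromones is then run on 17 (Rh(I) with an electron-poor (S)-biaryl bisphosphine or a chiral diene, toluene/H2O, rt to 50 °C). It gives (2S)-2-[4-(tert-butyldimethylsilyloxy)-3-methoxyphenyl]-5-hydroxy-7-methoxy-6-(3-methylbut-2-en-1-yl)chroman-4-one F2.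
- Soft enolisation and silylation (TMSOTf, Et3N, CH2Cl2, 0 °C) caps the 5-OH and forms the enol ether, which delivers 25.

**Step 7.**
- Risks: the hindered dianion may add in 1,4-fashion or react sluggishly with the vinylogous carbamate.
- The fallback replaces the halogen route by directed metalation and an enaminone annulation. It sets out from 7, so it also bypasses step 4, and comes back at 16.
- Phenol 7 is protected (MOMCl, iPr2NEt, CH2Cl2) as 1,3-dimethoxy-5-(methoxymethoxy)-2-(3-methylbut-2-en-1-yl)benzene F3.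
- n-BuLi (THF, 0 °C) lithiates between OMOM and OMe and gives [2,4-dimethoxy-6-(methoxymethoxy)-3-(3-methylbut-2-en-1-yl)phenyl]lithium F4.
- N-methoxy-N-methylacetamide then gives 1-[2,4-dimethoxy-6-(methoxymethoxy)-3-(3-methylbut-2-en-1-yl)phenyl]ethanone F5.
- DMF dimethyl acetal (100 °C) gives (E)-3-(dimethylamino)-1-[2,4-dimethoxy-6-(methoxymethoxy)-3-(3-methylbut-2-en-1-yl)phenyl]prop-2-en-1-one F6.
- HCl in MeOH/CH2Cl2 (40 °C) removes the MOM group and closes the ring to 16.

**Step 13.**
- Risks: DMDO may also attack the prenyl alkene, or the TMS enol ether may hydrolyse before it is oxidised.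
- The fallback exchanges alkene-type epoxidation for enolate hydroxylation. It sets out from 25 and comes back at 28.
- MeLi (2.2 equiv, THF, −78 to −20 °C) cleaves both O–SiMe3 bonds. This gives the dilithium 4-enolate 5-phenoxide of the (2S)-flavanone F7.
- At −78 °C, 2-(phenylsulfonyl)-3-phenyloxaziridine, which is inert to alkenes at this temperature, delivers oxygen anti to the 2-aryl group. The product is (2R,3R)-2-[4-(tert-butyldimethylsilyloxy)-3-methoxyphenyl]-3,5-dihydroxy-7-methoxy-6-(3-methylbut-2-en-1-yl)chroman-4-one F8.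
- TBAF/AcOH (THF, 0 °C) then gives 28.

## Further compounds

F1 | step 12 | [4-(tert-butyldimethylsilyloxy)-3-methoxyphenyl]boronic acid | COc1cc(B(O)O)ccc1O[Si](C)(C)C(C)(C)C
F2 | step 12 | (2S)-2-[4-(tert-butyldimethylsilyloxy)-3-methoxyphenyl]-5-hydroxy-7-methoxy-6-(3-methylbut-2-en-1-yl)chroman-4-one | COc1cc([C@H]2Oc3cc(OC)c(CC=C(C)C)c(O)c3C(=O)C2)ccc1O[Si](C)(C)C(C)(C)C
F3 | step 7 | 1,3-dimethoxy-5-(methoxymethoxy)-2-(3-methylbut-2-en-1-yl)benzene | COCOc1cc(OC)c(CC=C(C)C)c(OC)c1
F4 | step 7 | [2,4-dimethoxy-6-(methoxymethoxy)-3-(3-methylbut-2-en-1-yl)phenyl]lithium | COCOc1cc(OC)c(CC=C(C)C)c(OC)c1[Li]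
F5 | step 7 | 1-[2,4-dimethoxy-6-(methoxymethoxy)-3-(3-methylbut-2-en-1-yl)phenyl]ethanone | CC(=O)c1c(OCOC)cc(OC)c(CC=C(C)C)c1OC
F6 | step 7 | (E)-3-(dimethylamino)-1-[2,4-dimethoxy-6-(methoxymethoxy)-3-(3-methylbut-2-en-1-yl)phenyl]prop-2-en-1-one | CN(C)/C=C/C(=O)c1c(OCOC)cc(OC)c(CC=C(C)C)c1OC
F7 | step 13 | dilithium 4-enolate 5-phenoxide of the (2S)-flavanone | COc1cc([C@H]2Oc3cc(OC)c(CC=C(C)C)c(O[Li])c3C(O[Li])=C2)ccc1O[Si](C)(C)C(C)(C)C
F8 | step 13 | (2R,3R)-2-[4-(tert-butyldimethylsilyloxy)-3-methoxyphenyl]-3,5-dihydroxy-7-methoxy-6-(3-methylbut-2-en-1-yl)chroman-4-one | COc1cc([C@H]2Oc3cc(OC)c(CC=C(C)C)c(O)c3C(=O)[C@@H]2O)ccc1O[Si](C)(C)C(C)(C)C
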